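**Retrosynthetic overview**
1. The quinone is taken back to the bis-MOM hydroquinone 22 (MOM removal, oxidation) and then to the C8 phenol 21 (O-methylation).
2. Key disconnection: in 21 the ring oxygen O1 on C8a and the oxygen on C8 sit on neighbouring carbons of the benzo ring, beside the C7 methoxy group. Both C–O bonds are made from the C8–C8a aryne of bromo alcohol 17: the alkoxide adds at C8a, and the C8 anion is borylated and oxidised.
3. 17 comes from auxiliary-controlled benzylation of the arylacetyl imide 11 with benzylic bromide 14, which sets C3, followed by hydride cleavage.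
4. 11 comes from pentamethoxybenzene 1 through quinone 2, bis-MOM ether 4, ortho-lithiation/ethylene oxide and oxidation to acid 8.
5. Ring order: both six-membered carbocycles are bought; the pyran ring is the only ring formed, in step 11.

Key step: step 11

Assumption: 1, 9 and 12 are purchased, and the two quinone oxygens introduced in step 1 are taken to come from water (ipso attack with loss of methanol).

**Route**

Step 1
Reactants: 1 pentamethoxybenzene
Product: 2 2,3,5-trimethoxy-1,4-benzoquinone
Conditions: (NH4)2Ce(NO3)6 (2.2 equiv), MeCN/H2O, 0 °C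
Reagents that add atoms: water, O
Why: Oxidative demethylation of a para-dimethoxyarene by tetravalent cerium should give the para-quinone, and since the C1/C4 and C2/C5 methoxy pairs of 1 lead to the same product only one quinone is expected.

Step 2
Reactants: 2 2,3,5-trimethoxy-1,4-benzoquinone
Product: 3 2,3,5-trimethoxybenzene-1,4-diol
Conditions: Na2S2O4, EtOAc/H2O, rt, argon
Reagents that add atoms: none
Why: Dithionite reduction of a quinone to its hydroquinone is fast in a two-phase system, and exclusion of air should keep the electron-rich hydroquinone from re-oxidising.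

Step 3
Reactants: 3 2,3,5-trimethoxybenzene-1,4-diol
Product: 4 1,4-bis(methoxymethoxy)-2,3,5-trimethoxybenzene
Conditions: MOMCl, i-Pr2NEt, CH2Cl2, 0 °C to reflux, argon
Reagents that add atoms: chloromethyl methyl ether, COCCl
Why: Williamson-type O-alkylation of both phenols with the reactive chloromethyl ether should proceed under amine base, which avoids the air-sensitive hydroquinone dianion.

Step 4
Reactants: 4 1,4-bis(methoxymethoxy)-2,3,5-trimethoxybenzene
Product: 6 2-[2,5-bis(methoxymethoxy)-3,4,6-trimethoxyphenyl]ethan-1-ol, via aryllithium 5 (not isolated)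
Conditions: n-BuLi, TMEDA, THF, −78 to 0 °C; then ethylene oxide, 0 °C to rt; H2O
Reagents that add atoms: ethylene oxide, C1CO1
Why: Directed ortho-metalation at the only ring hydrogen, flanked by an OMOM and an OMe group, followed by epoxide opening by the aryllithium should give the 2-arylethanol.

Step 5
Reactants: 6 2-[2,5-bis(methoxymethoxy)-3,4,6-trimethoxyphenyl]ethan-1-ol
Product: 8 2-[2,5-bis(methoxymethoxy)-3,4,6-trimethoxyphenyl]acetic acid, via arylacetaldehyde 7 (not isolated)
Conditions: TEMPO (cat.), NaClO2, NaOCl (cat.), MeCN/phosphate buffer pH 6.7, 35 °C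
Reagents that add atoms: sodium chlorite, [Na+].[O-]Cl=O
Why: Oxoammonium-catalysed alcohol oxidation with chlorite as terminal oxidant (Anelli-type) should give the acid through aldehyde 7 at near-neutral pH, where the MOM acetals are stable and the fully substituted ring offers no site for chlorination.

Step 6
Reactants: 8 2-[2,5-bis(methoxymethoxy)-3,4,6-trimethoxyphenyl]acetic acid; 9 (S)-4-benzyl-1,3-oxazolidin-2-one
Product: 11 (4S)-4-benzyl-3-{[2,5-bis(methoxymethoxy)-3,4,6-trimethoxyphenyl]acetyl}-1,3-oxazolidin-2-one, via mixed pivalic anhydride 10 (not isolated)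
Conditions: t-BuCOCl, Et3N, THF, −20 °C; then LiCl, 9, −20 °C to rt
Reagents that add atoms: none
Why: N-Acylation of the oxazolidinone through the mixed pivalic anhydride with LiCl activation should occur at the less hindered arylacetyl carbonyl and leaves the auxiliary stereocentre untouched.

Step 7
Reactants: 12 3-bromo-4,5-dimethoxybenzaldehyde
Product: 13 (3-bromo-4,5-dimethoxyphenyl)methanol
Conditions: NaBH4, MeOH, 0 °C
Reagents that add atoms: none
Why: Borohydride reduction of the aldehyde gives the benzylic alcohol without touching the aryl bromide.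

Step 8
Reactants: 13 (3-bromo-4,5-dimethoxyphenyl)methanol
Product: 14 1-bromo-5-(bromomethyl)-2,3-dimethoxybenzene
Conditions: PBr3, CH2Cl2, 0 °C
Reagents that add atoms: phosphorus tribromide, BrP(Br)Br
Why: The benzylic alcohol is converted into the bromide by bromide displacement of its phosphite ester (SN2).

Step 9
Reactants: 11 (4S)-4-benzyl-3-{[2,5-bis(methoxymethoxy)-3,4,6-trimethoxyphenyl]acetyl}-1,3-oxazolidin-2-one; 14 1-bromo-5-(bromomethyl)-2,3-dimethoxybenzene
Product: 16 (4S)-4-benzyl-3-{(2S)-2-[2,5-bis(methoxymethoxy)-3,4,6-trimethoxyphenyl]-3-(3-bromo-4,5-dimethoxyphenyl)propanoyl}-1,3-oxazolidin-2-one, via sodium Z-enolate 15 (not isolated)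
Conditions: NaN(SiMe3)2, THF, −78 °C; then 14, −78 to −40 °C; aq NH4Cl
Reagents that add atoms: none
Why: Evans asymmetric alkylation: the chelated Z-enolate 15 is shielded on one face by the C4 benzyl group of the (S)-auxiliary, so the benzylic bromide should enter from the opposite face and set the (S) configuration at the α-carbon, the later C3.

Step 10
Reactants: 16 (4S)-4-benzyl-3-{(2S)-2-[2,5-bis(methoxymethoxy)-3,4,6-trimethoxyphenyl]-3-(3-bromo-4,5-dimethoxyphenyl)propanoyl}-1,3-oxazolidin-2-one
Product: 17 (2S)-2-[2,5-bis(methoxymethoxy)-3,4,6-trimethoxyphenyl]-3-(3-bromo-4,5-dimethoxyphenyl)propan-1-ol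
Conditions: LiBH4, THF, MeOH (1 equiv), 0 °C
Reagents that add atoms: none
Why: Reductive cleavage of the N-acyloxazolidinone by LiBH4 attacks the exocyclic carbonyl without enolisation, so the primary alcohol should form with the (S) centre intact and with the aryl bromide and MOM groups untouched.

Step 11
Reactants: 17 (2S)-2-[2,5-bis(methoxymethoxy)-3,4,6-trimethoxyphenyl]-3-(3-bromo-4,5-dimethoxyphenyl)propan-1-ol
Product: 21 (3S)-3-[2,5-bis(methoxymethoxy)-3,4,6-trimethoxyphenyl]-6,7-dimethoxychroman-8-ol, via aryne alkoxide 18 (not isolated), via C8 aryllithium 19 (not isolated), via C8 boronate 20 (not isolated)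
Conditions: lithium 2,2,6,6-tetramethylpiperidide (4 equiv, from 2,2,6,6-tetramethylpiperidine 4.4 equiv and n-BuLi 4.0 equiv), THF, −78 to 0 °C; then B(OMe)3, −78 °C to rt; then H2O2, aq NaOH, 0 °C to rt
Reagents that add atoms: hydrogen peroxide, OO
Why: The lithium amide forms the alkoxide and then removes the only hydrogen ortho to bromine (on the future C8a), and loss of LiBr gives the C8–C8a aryne 18. The tethered alkoxide adds to C8a and closes the pyran ring in a 6-exo-dig-type mode, the closest known reaction type being the cyclisation of tethered alkoxides or amides onto base-generated arynes with electrophilic quench of the new aryl anion. Addition at C8a rather than C8 is the selectivity needed; it is secured by the tether (attack at C8 would need a bridged seven-membered ring) and by the C7 methoxy group, whose inductive pull stabilises the carbanion developing at C8. Aryllithium 19, flanked by O1 and the C7 methoxy oxygen, should resist protonation by tetramethylpiperidine and is captured by B(OMe)3 as boronate 20, which alkaline H2O2 oxidises to the phenol by 1,2-aryl shift from boron to oxygen at the same carbon. No stereocentre is formed; the C3–H is far too weakly acidic for the amide base, so the (S) configuration from step 9 is carried through.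

Step 12
Reactants: 21 (3S)-3-[2,5-bis(methoxymethoxy)-3,4,6-trimethoxyphenyl]-6,7-dimethoxychroman-8-ol
Product: 22 (3S)-3-[2,5-bis(methoxymethoxy)-3,4,6-trimethoxyphenyl]-6,7,8-trimethoxychroman
Conditions: MeI, K2CO3, DMF, rt
Reagents that add atoms: iodomethane, CI
Why: Williamson O-methylation of the C8 phenoxide should be clean because the molecule has no other acidic site.

Step 13
Reactants: 22 (3S)-3-[2,5-bis(methoxymethoxy)-3,4,6-trimethoxyphenyl]-6,7,8-trimethoxychroman
Product: 24 2,3,5-trimethoxy-6-[(3S)-6,7,8-trimethoxychroman-3-yl]-1,4-benzoquinone, via hydroquinone 23 (not isolated)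
Conditions: 3 M HCl, MeOH/THF, 45 °C, argon; then aq FeCl3, 0 °C to rt
Reagents that add atoms: none
Why: Acid-catalysed acetal cleavage (transacetalisation to dimethoxymethane) frees hydroquinone 23, which trivalent iron should oxidise to the para-quinone while the less electron-rich chroman ring stays intact, and the acidic medium avoids epimerisation at C3.

**Compound list**
1 | pentamethoxybenzene | COc1cc(OC)c(OC)c(OC)c1OC | starting material
2 | 2,3,5-trimethoxy-1,4-benzoquinone | COC1=CC(=O)C(OC)=C(OC)C1=O | intermediate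
3 | 2,3,5-trimethoxybenzene-1,4-diol | COc1cc(O)c(OC)c(OC)c1O | intermediate
4 | 1,4-bis(methoxymethoxy)-2,3,5-trimethoxybenzene | COCOc1cc(OC)c(OCOC)c(OC)c1OC | intermediate
5 | [2,5-bis(methoxymethoxy)-3,4,6-trimethoxyphenyl]lithium | [Li]c1c(OCOC)c(OC)c(OC)c(OCOC)c1OC | intermediate
6 | 2-[2,5-bis(methoxymethoxy)-3,4,6-trimethoxyphenyl]ethan-1-ol | OCCc1c(OCOC)c(OC)c(OC)c(OCOC)c1OC | intermediate
7 | [2,5-bis(methoxymethoxy)-3,4,6-trimethoxyphenyl]acetaldehyde | O=CCc1c(OCOC)c(OC)c(OC)c(OCOC)c1OC | intermediate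
8 | 2-[2,5-bis(methoxymethoxy)-3,4,6-trimethoxyphenyl]acetic acid | OC(=O)Cc1c(OCOC)c(OC)c(OC)c(OCOC)c1OC | intermediate
9 | (S)-4-benzyl-1,3-oxazolidin-2-one | O=C1OC[C@H](Cc2ccccc2)N1 | starting material
10 | mixed anhydride of acid 8 with pivalic acid | CC(C)(C)C(=O)OC(=O)Cc1c(OCOC)c(OC)c(OC)c(OCOC)c1OC | intermediate
11 | (4S)-4-benzyl-3-{[2,5-bis(methoxymethoxy)-3,4,6-trimethoxyphenyl]acetyl}-1,3-oxazolidin-2-one | O=C1OC[C@H](Cc2ccccc2)N1C(=O)Cc1c(OCOC)c(OC)c(OC)c(OCOC)c1OC | intermediate
12 | 3-bromo-4,5-dimethoxybenzaldehyde | COc1cc(C=O)cc(Br)c1OC | starting material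
13 | (3-bromo-4,5-dimethoxyphenyl)methanol | COc1cc(CO)cc(Br)c1OC | intermediate
14 | 1-bromo-5-(bromomethyl)-2,3-dimethoxybenzene | COc1cc(CBr)cc(Br)c1OC | intermediate
15 | sodium Z-enolate of imide 11 | O=C1OC[C@H](Cc2ccccc2)N1/C([O-])=C/c1c(OCOC)c(OC)c(OC)c(OCOC)c1OC.[Na+] | intermediate
16 | (4S)-4-benzyl-3-{(2S)-2-[2,5-bis(methoxymethoxy)-3,4,6-trimethoxyphenyl]-3-(3-bromo-4,5-dimethoxyphenyl)propanoyl}-1,3-oxazolidin-2-one | O=C1OC[C@H](Cc2ccccc2)N1C(=O)[C@@H](Cc1cc(Br)c(OC)c(OC)c1)c1c(OCOC)c(OC)c(OC)c(OCOC)c1OC | intermediate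
17 | (2S)-2-[2,5-bis(methoxymethoxy)-3,4,6-trimethoxyphenyl]-3-(3-bromo-4,5-dimethoxyphenyl)propan-1-ol | COc1c(OCOC)c(OC)c(OC)c(OCOC)c1[C@@H](CO)Cc1cc(Br)c(OC)c(OC)c1 | intermediate
18 | lithium alkoxide of the C8–C8a aryne derived from 17 | [Li+].[O-]C[C@@H](CC1=CC(OC)=C(OC)C#C1)c1c(OCOC)c(OC)c(OC)c(OCOC)c1OC | intermediate
19 | (3S)-3-[2,5-bis(methoxymethoxy)-3,4,6-trimethoxyphenyl]-6,7-dimethoxychroman-8-yllithium | COc1c(OCOC)c(OC)c(OC)c(OCOC)c1[C@H]1COc2c(cc(OC)c(OC)c2[Li])C1 | intermediate
20 | dimethyl {(3S)-3-[2,5-bis(methoxymethoxy)-3,4,6-trimethoxyphenyl]-6,7-dimethoxychroman-8-yl}boronate | COc1c(OCOC)c(OC)c(OC)c(OCOC)c1[C@H]1COc2c(cc(OC)c(OC)c2B(OC)OC)C1 | intermediate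
21 | (3S)-3-[2,5-bis(methoxymethoxy)-3,4,6-trimethoxyphenyl]-6,7-dimethoxychroman-8-ol | COc1c(OCOC)c(OC)c(OC)c(OCOC)c1[C@H]1COc2c(cc(OC)c(OC)c2O)C1 | intermediate
22 | (3S)-3-[2,5-bis(methoxymethoxy)-3,4,6-trimethoxyphenyl]-6,7,8-trimethoxychroman | COc1c(OCOC)c(OC)c(OC)c(OCOC)c1[C@H]1COc2c(cc(OC)c(OC)c2OC)C1 | intermediate
23 | 2,3,5-trimethoxy-6-[(3S)-6,7,8-trimethoxychroman-3-yl]benzene-1,4-diol | COc1c(O)c(OC)c(OC)c(O)c1[C@H]1COc2c(cc(OC)c(OC)c2OC)C1 | intermediate
24 | 2,3,5-trimethoxy-6-[(3S)-6,7,8-trimethoxychroman-3-yl]-1,4-benzoquinone (CNP0344638.1) | COC1=C(OC)C(=O)C([C@H]2COc3c(cc(OC)c(OC)c3OC)C2)=C(OC)C1=O | target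

**Step count**
Total: 13 steps. Longest linear sequence: 11 steps (steps 1–6 and 9–13, from pentamethoxybenzene); steps 7–8 form the two-step side branch to bromide 14.

**Steps most likely to fail, with fallbacks**

Step 11. The aryl anion 19 may be protonated by tetramethylpiperidine before boron capture, which would leave hydrogen at C8. The amide may also add to the aryne, or the bromine may migrate before cyclisation. The fallback leaves the aryne chemistry and makes the O1–C8a bond by metal-catalysed etherification, with the C8 methoxy group already in place. It sets out from imide 11 and comes back to the route at 22. Commercial 2-bromo-3,4,5-trimethoxybenzaldehyde (COc1cc(C=O)c(Br)c(OC)c1OC) is reduced with NaBH4 in MeOH to (2-bromo-3,4,5-trimethoxyphenyl)methanol F1, and PBr3 converts this into 2-bromo-1-(bromomethyl)-3,4,5-trimethoxybenzene F2. The sodium enolate of 11 (NaN(SiMe3)2, THF, −78 °C) is alkylated with F2 to give the (2S)-imide F3, under the same facial control as in step 9. LiBH4 then gives the (2S)-bromo alcohol F4. Intramolecular C–O coupling of the Buchwald–Hartwig type (Pd(OAc)2, 2-(di-tert-butylphosphino)-1,1'-binaphthyl, Cs2CO3, toluene, 70 °C, through zerovalent palladium) should close the pyran ring and give 22 directly.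

Step 9. The di-ortho-substituted aryl enolate is hindered. Alkylation may stay incomplete, the enolate may break down to an aryl ketene with loss of the auxiliary on warming, or the acidic α-aryl centre may epimerise during quench. The fallback sets the stereocentre by hydrogenation instead of alkylation. It sets out from acid 8 and aldehyde 12 and comes back at alcohol 17. Perkin condensation of 8 with 12 (Ac2O, Et3N, 100 °C) should give (E)-2-[2,5-bis(methoxymethoxy)-3,4,6-trimethoxyphenyl]-3-(3-bromo-4,5-dimethoxyphenyl)acrylic acid F5. Asymmetric hydrogenation with Ru(OAc)2(BINAP) (H2, MeOH) should give the (2S)-propanoic acid F6; the BINAP antipode that delivers the (S)-acid is fixed in a test run by correlation with 17 from the auxiliary route. Reduction of F6 with BH3·SMe2 in THF, which spares the aryl bromide, gives 17.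

Step 1. The radical cation of 1 may couple through its free ring position to biaryls and diquinones, or be over-oxidised, so that little monoquinone 2 is formed. The fallback blocks the free position before the oxidation. It sets out from 1 and comes back at acid 8. Lithiation of 1 at its only ring hydrogen (n-BuLi, THF, 0 °C) and allylation (CuBr·SMe2 cat., allyl bromide) give 1-allyl-2,3,4,5,6-pentamethoxybenzene F7. Oxidative demethylation of this fully substituted ring with (NH4)2Ce(NO3)6 in MeCN/H2O should give 2-allyl-3,5,6-trimethoxy-1,4-benzoquinone F8. Na2S2O4 reduces it to 2-allyl-3,5,6-trimethoxybenzene-1,4-diol F9, and MOMCl/i-Pr2NEt gives 1-allyl-2,5-bis(methoxymethoxy)-3,4,6-trimethoxybenzene F10. Lemieux–Johnson cleavage (OsO4 cat., NaIO4, 2,6-lutidine, dioxane/H2O) gives aldehyde 7, here isolated, and Pinnick oxidation (NaClO2, NaH2PO4, 2-methyl-2-butene, t-BuOH/H2O) gives 8.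

**Further compounds**
F1 | step 11 | (2-bromo-3,4,5-trimethoxyphenyl)methanol | COc1cc(CO)c(Br)c(OC)c1OC
F2 | step 11 | 2-bromo-1-(bromomethyl)-3,4,5-trimethoxybenzene | COc1cc(CBr)c(Br)c(OC)c1OC
F3 | step 11 | (4S)-4-benzyl-3-{(2S)-2-[2,5-bis(methoxymethoxy)-3,4,6-trimethoxyphenyl]-3-(2-bromo-3,4,5-trimethoxyphenyl)propanoyl}-1,3-oxazolidin-2-one | O=C1OC[C@H](Cc2ccccc2)N1C(=O)[C@@H](Cc1cc(OC)c(OC)c(OC)c1Br)c1c(OCOC)c(OC)c(OC)c(OCOC)c1OC
F4 | step 11 | (2S)-2-[2,5-bis(methoxymethoxy)-3,4,6-trimethoxyphenyl]-3-(2-bromo-3,4,5-trimethoxyphenyl)propan-1-ol | COc1c(OCOC)c(OC)c(OC)c(OCOC)c1[C@@H](CO)Cc1cc(OC)c(OC)c(OC)c1Br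
F5 | step 9 | (E)-2-[2,5-bis(methoxymethoxy)-3,4,6-trimethoxyphenyl]-3-(3-bromo-4,5-dimethoxyphenyl)acrylic acid | OC(=O)/C(=C/c1cc(Br)c(OC)c(OC)c1)c1c(OCOC)c(OC)c(OC)c(OCOC)c1OC
F6 | step 9 | (2S)-2-[2,5-bis(methoxymethoxy)-3,4,6-trimethoxyphenyl]-3-(3-bromo-4,5-dimethoxyphenyl)propanoic acid | OC(=O)[C@@H](Cc1cc(Br)c(OC)c(OC)c1)c1c(OCOC)c(OC)c(OC)c(OCOC)c1OC
F7 | step 1 | 1-allyl-2,3,4,5,6-pentamethoxybenzene | C=CCc1c(OC)c(OC)c(OC)c(OC)c1OC
F8 | step 1 | 2-allyl-3,5,6-trimethoxy-1,4-benzoquinone | C=CCC1=C(OC)C(=O)C(OC)=C(OC)C1=O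
F9 | step 1 | 2-allyl-3,5,6-trimethoxybenzene-1,4-diol | C=CCc1c(OC)c(O)c(OC)c(OC)c1O
F10 | step 1 | 1-allyl-2,5-bis(methoxymethoxy)-3,4,6-trimethoxybenzene | C=CCc1c(OC)c(OCOC)c(OC)c(OC)c1OCOC
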